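(Its constants are those of an exercise; the flask was simulated.)

A small charge of starting complex, 0.10 M, stands against 0.400 M of incoming ligand in each set-up you are taking over:

| flask | starting complex | incoming ligand | time | remark |
|---|---|---|---|---|
| east | 0.10 M (fed, over 1.00 min) | 0.400 M | 2.0 min | a stirred flask in which starting complex is dosed at a steady rate over 1.00 min without added volume, worked up at 2.0 min |
| south | 0.10 M | 0.400 M | 2.0 min | everything together in a closed stirred flask, run for 2.0 min |
| south-east | 0.10 M | 0.400 M |  | one stirred flow tank at steady state, fed with the mixture as stated, mean residence time 2.0 min |
| west | 0.10 M | 0.400 M | 2.0 min | a tube with plug flow, the mixed feed as stated, residence time 2.0 min |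

    starting complex + incoming ligand ⇌ leaving ligand + complex with one exchanged (K1 = 0.084, k1 = 0.037 /M/s)
    complex with one exchanged + incoming ligand ⇌ leaving ligand + complex with two exchanged (K2 = 0.081, k2 = 0.014 /M/s)
    complex with two exchanged + incoming ligand ⇌ leaving ligand + complex with three exchanged (K3 = 0.49, k3 = 0.039 /M/s)
    complex with three exchanged + incoming ligand → over-reaction product (k4 = 0.066 /M/s)

- the stated concentrations are those of everything mixed, before any reaction; amounts are the same in each set-up
- the feed brings no volume worth counting
- run time (east): 2.0 min

- the set-up with the highest share of complex with three exchanged in all that became complex with three exchanged or over-reaction product, at the outlet or at the end ("none" if the first two lie within 2 percentage points) (east / south / south-east / west / none)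
- share of complex with three exchanged in all that became complex with three exchanged or over-reaction product, at the outlet or at the end, east
- share of complex with three exchanged in all that became complex with three exchanged or over-reaction product, at the outlet or at the end, south
- share of complex with three exchanged in all that became complex with three exchanged or over-reaction product, at the outlet or at the end, south-east
- share of complex with three exchanged in all that became complex with three exchanged or over-reaction product, at the outlet or at the end, west

This is my reckoning before any run. Incoming ligand turns complex with three exchanged into over-reaction product. With the ligand held at its charge, a simplification of mine, this loss is pseudo-first-order, with 0.066 /M/s times that charge giving 1.58 /min. In the south flask its half-life by step 4 alone is 0.44 min, shorter than the 2.0 min run, so much of it will be lost. Carry N = 3.17, the ageing count: the constant of step 4 times the ligand charge times the time a portion has spent in the flask.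

In the south flask and the west tube, I assume that the making of complex with three exchanged rises in step with time. Its share is then 2(N − 1 + exp(−N))/(N·N), or 44.0%. In the east flask the average portion is younger by 0.500 min, so N becomes 2.38 and the share 52.0%. In the south-east tank the share is one over one plus N, 24.0%. So expect east on top. Leave the ligand charge and the time as they are; both stand in N = 3.17.

The forecast names east as best, with 52% for east, 44% for south, 44% for west and 26.8% for south-east, and of east it says “dosing delays the chain”. We part on the south-east tank, where I reckoned 24.0%.

The simulation gives east as best: 51.7% for east, 44.1% for south, 44.1% for west and 26.8% for south-east. With ligand at 0.345 M or 0.461 M the east share has moved 5 points, which takes it outside the forecast's range of 48% to 56%. In the south-east tank, one over the share, less one, is N times the fraction of ligand left, so that fraction reads 86.2% of its charge.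

Now take the west tube with 0.025 M of starting complex. N holds no starting complex, so it stays 3.17 and gives 44.0% again; the simulation gives 45.1%.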